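**Plan**

- Retrosynthesis: remove the three silyl groups, then cut C2–C3 of ring C (the ring-closing bond), then the diazo group back to the acetyl CH3, then the O1–CH2 ether bond, then the two ring A O–Si bonds, and last the C8–prenyl bond.
- Enabling feature: C2 is both benzylic to ring B and bonded to the ring oxygen O1, so in the open form it is the CH2 of a benzyl aryl ether; it lies 1,6 to C3, the α-carbon of the C4 aryl ketone, which can be made a diazo (carbenoid) carbon.
- Forward: ring A comes from phloroacetophenone (C-prenylated, then bis-silylated); ring B together with C2 comes from vanillin as a benzyl alcohol; the two are joined through O1 by Mitsunobu etherification, so the "benzyl ether" is the future C2-aryl unit.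
- The acetyl methyl group is converted into the diazoketone; an enantioselective carbenoid 1,6 C–H insertion then closes ring C and sets C2 from an achiral precursor; global desilylation ends the route.
- Stereochemistry: the single stereocentre (2S) comes from the chiral dirhodium carboxylate catalyst, which selects one of the two enantiotopic benzylic hydrogens; no strongly basic step follows that could open ring C.
- Helpers: triisopropylsilyl ethers (no C–H next to oxygen, so no second insertion site; removed last), a trifluoroacetyl group (activates the methyl ketone for diazo transfer, lost in the same step) and the diazo group (lost as N2).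

Key step: step 7

Assumption: the bis-silylation of step 4 is taken to spare the hydroxyl wedged between the acetyl and prenyl groups (to be confirmed by NOE/HMBC before step 5), and the catalyst enantiomer that furnishes the (2S) product is the one used, its sense of induction to be verified on the first run, both enantiomers being equally available.

**Route**

Step 1
Reactants: 1 vanillin
Product: 2 3-methoxy-4-(triisopropylsilyloxy)benzaldehyde
Conditions: TIPSCl, imidazole, DMF, rt
Reagents that add atoms: triisopropylsilyl chloride, CC(C)[Si](Cl)(C(C)C)C(C)C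
Why: Standard imidazole-mediated silylation of a phenol, giving a silyl ether that carries no C–H next to oxygen and survives all later steps.

Step 2
Reactants: 2 3-methoxy-4-(triisopropylsilyloxy)benzaldehyde
Product: 3 [3-methoxy-4-(triisopropylsilyloxy)phenyl]methanol
Conditions: NaBH4, MeOH/THF, 0 °C
Reagents that add atoms: none
Why: Borohydride reduction of an aromatic aldehyde to the benzylic alcohol, which leaves the aryl silyl ether intact at 0 °C.

Step 3
Reactants: 4 2,4,6-trihydroxyacetophenone (phloroacetophenone); 5 prenyl bromide (1-bromo-3-methylbut-2-ene)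
Product: 6 1-[2,4,6-trihydroxy-3-(3-methylbut-2-en-1-yl)phenyl]ethan-1-one
Conditions: DBU, THF, 0 °C to rt, 5 as limiting reagent
Reagents that add atoms: none
Why: Nuclear (C-) prenylation of the phloroglucinol-type phenoxide, a known direct alkylation of this ketone whose two free ring positions are equivalent, so only the degree of alkylation has to be controlled by stoichiometry and chromatography.

Step 4
Reactants: 6 1-[2,4,6-trihydroxy-3-(3-methylbut-2-en-1-yl)phenyl]ethan-1-one
Product: 7 1-[2-hydroxy-3-(3-methylbut-2-en-1-yl)-4,6-bis(triisopropylsilyloxy)phenyl]ethan-1-one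
Conditions: TIPSCl (2.1 equiv), imidazole, DMF, 0 °C to rt
Reagents that add atoms: triisopropylsilyl chloride, CC(C)[Si](Cl)(C(C)C)C(C)C
Why: Selective phenol silylation, in which the non-chelated para hydroxyl and then the less hindered ortho hydroxyl (flanked by acetyl and H) should react with the bulky silyl chloride, while the hydroxyl between acetyl and prenyl stays as the chelated phenol, the usual outcome of partial protection of 3-substituted phloroacetophenones.

Step 5
Reactants: 7 1-[2-hydroxy-3-(3-methylbut-2-en-1-yl)-4,6-bis(triisopropylsilyloxy)phenyl]ethan-1-one; 3 [3-methoxy-4-(triisopropylsilyloxy)phenyl]methanol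
Product: 8 1-[2-{[3-methoxy-4-(triisopropylsilyloxy)phenyl]methoxy}-3-(3-methylbut-2-en-1-yl)-4,6-bis(triisopropylsilyloxy)phenyl]ethan-1-one
Conditions: PPh3, DIAD, THF, 0 °C to rt
Reagents that add atoms: none
Why: Mitsunobu etherification of an acidic ortho-acylphenol with a primary benzylic alcohol, under neutral conditions that keep the aryl silyl ethers, which carbonate alkylation in DMF would cleave.

Step 6
Reactants: 8 1-[2-{[3-methoxy-4-(triisopropylsilyloxy)phenyl]methoxy}-3-(3-methylbut-2-en-1-yl)-4,6-bis(triisopropylsilyloxy)phenyl]ethan-1-one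
Product: 10 2-diazo-1-[2-{[3-methoxy-4-(triisopropylsilyloxy)phenyl]methoxy}-3-(3-methylbut-2-en-1-yl)-4,6-bis(triisopropylsilyloxy)phenyl]ethan-1-one, via trifluoroacetyl diketone 9 (not isolated)
Conditions: LiN(SiMe3)2, THF, −78 °C; CF3CO2CH2CF3, −78 °C; AcOH quench; then MsN3, Et3N, H2O (1 equiv), MeCN, rt
Reagents that add atoms: 2,2,2-trifluoroethyl trifluoroacetate, O=C(OCC(F)(F)F)C(F)(F)F (its trifluoroacetyl group stays in 9 only); methanesulfonyl azide, CS(=O)(=O)N=[N+]=[N-]
Why: Detrifluoroacetylative diazo transfer, in which the kinetic lithium enolate of the methyl ketone is C-acylated (crossed Claisen condensation) to the activated 1,3-diketone 9 and mesyl azide then transfers N2 with loss of the trifluoroacetyl group as the N-acylsulfonamide, leaving silyl ethers, benzyl ether and alkene untouched.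

Step 7
Reactants: 10 2-diazo-1-[2-{[3-methoxy-4-(triisopropylsilyloxy)phenyl]methoxy}-3-(3-methylbut-2-en-1-yl)-4,6-bis(triisopropylsilyloxy)phenyl]ethan-1-one
Product: 11 (2S)-2-[3-methoxy-4-(triisopropylsilyloxy)phenyl]-8-(3-methylbut-2-en-1-yl)-5,7-bis(triisopropylsilyloxy)-2,3-dihydro-4H-chromen-4-one
Conditions: Rh2(PTTL)4 (dirhodium tetrakis[N-phthaloyl-tert-leucinate], 1 mol %; ligand of the handedness that delivers 11), CH2Cl2, 4 Å MS, 0 °C to rt, 10 added over 3 h by syringe pump to 0.01 M final concentration
Reagents that add atoms: none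
Why: The dirhodium tetracarboxylate expels N2 from 10 to give an electrophilic rhodium carbenoid on the carbon that becomes C3, and this carbon inserts, through a concerted but asynchronous three-centre transition state with hydride-transfer character, into one of the two enantiotopic C–H bonds of the ArO–CH2–Ar' group lying 1,6 to it, so that the C2–C3 and C3–H bonds form together. The closest known reaction type is the intramolecular C–H insertion of 2-alkoxyaryl α-diazoketones to chroman-4-ones under catalysis by chiral divalent rhodium carboxylates. Ring C closes as a six-membered ring by 1,6 C–H insertion through a chair-like transition state in which four of the six ring atoms (C4, C4a, C8a and O1) are already held in place by ring A. The C2 stereocentre is set by the chiral carboxylate ligands, which differentiate the two enantiotopic benzylic hydrogens; the enantiomer of the PTTL catalyst is chosen for the (2S) product. The step needs chemoselectivity for 1,6 insertion over oxonium ylide formation followed by Stevens shift of the benzyl group, over reaction at the second ortho oxygen and over cyclopropanation of the prenyl alkene. The substrate secures this because the benzylic C–H is activated by both the ether oxygen and the electron-rich 4-silyloxy-3-methoxyphenyl ring, the second ortho oxygen carries a bulky silicon group and no α C–H, the hindered aryl ether oxygen is a poor ylide donor toward a carboxylate-ligated carbenoid, and the prenyl group sits meta to the carbenoid arm and cannot reach it, while slow addition at high dilution suppresses bimolecular cyclopropanation and carbene dimerisation.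

Step 8
Reactants: 11 (2S)-2-[3-methoxy-4-(triisopropylsilyloxy)phenyl]-8-(3-methylbut-2-en-1-yl)-5,7-bis(triisopropylsilyloxy)-2,3-dihydro-4H-chromen-4-one
Product: 12 (2S)-5,7-dihydroxy-2-(4-hydroxy-3-methoxyphenyl)-8-(3-methylbut-2-en-1-yl)-2,3-dihydro-4H-chromen-4-one (the target)
Conditions: Bu4NF (3.3 equiv), AcOH (3.5 equiv), THF, 0 °C
Reagents that add atoms: none
Why: Fluoride cleavage of the three aryl silyl ethers under acetic acid buffering, which keeps the phenoxide concentration low so that neither retro-oxa-Michael opening of ring C (which would scramble C2) nor acid-promoted cyclisation of the prenyl group onto the C7 hydroxyl should occur.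

**Compound list**

1 | vanillin (4-hydroxy-3-methoxybenzaldehyde) | COc1cc(C=O)ccc1O | starting material
2 | 3-methoxy-4-(triisopropylsilyloxy)benzaldehyde | COc1cc(C=O)ccc1O[Si](C(C)C)(C(C)C)C(C)C | intermediate
3 | [3-methoxy-4-(triisopropylsilyloxy)phenyl]methanol | COc1cc(CO)ccc1O[Si](C(C)C)(C(C)C)C(C)C | intermediate
4 | 2,4,6-trihydroxyacetophenone (phloroacetophenone) | CC(=O)c1c(O)cc(O)cc1O | starting material
5 | prenyl bromide (1-bromo-3-methylbut-2-ene) | CC(C)=CCBr | starting material
6 | 1-[2,4,6-trihydroxy-3-(3-methylbut-2-en-1-yl)phenyl]ethan-1-one | CC(=O)c1c(O)cc(O)c(CC=C(C)C)c1O | intermediate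
7 | 1-[2-hydroxy-3-(3-methylbut-2-en-1-yl)-4,6-bis(triisopropylsilyloxy)phenyl]ethan-1-one | CC(=O)c1c(O[Si](C(C)C)(C(C)C)C(C)C)cc(O[Si](C(C)C)(C(C)C)C(C)C)c(CC=C(C)C)c1O | intermediate
8 | 1-[2-{[3-methoxy-4-(triisopropylsilyloxy)phenyl]methoxy}-3-(3-methylbut-2-en-1-yl)-4,6-bis(triisopropylsilyloxy)phenyl]ethan-1-one | CC(=O)c1c(O[Si](C(C)C)(C(C)C)C(C)C)cc(O[Si](C(C)C)(C(C)C)C(C)C)c(CC=C(C)C)c1OCc1ccc(O[Si](C(C)C)(C(C)C)C(C)C)c(OC)c1 | intermediate
9 | 4,4,4-trifluoro-1-[2-{[3-methoxy-4-(triisopropylsilyloxy)phenyl]methoxy}-3-(3-methylbut-2-en-1-yl)-4,6-bis(triisopropylsilyloxy)phenyl]butane-1,3-dione | O=C(CC(=O)C(F)(F)F)c1c(O[Si](C(C)C)(C(C)C)C(C)C)cc(O[Si](C(C)C)(C(C)C)C(C)C)c(CC=C(C)C)c1OCc1ccc(O[Si](C(C)C)(C(C)C)C(C)C)c(OC)c1 | intermediate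
10 | 2-diazo-1-[2-{[3-methoxy-4-(triisopropylsilyloxy)phenyl]methoxy}-3-(3-methylbut-2-en-1-yl)-4,6-bis(triisopropylsilyloxy)phenyl]ethan-1-one | [N-]=[N+]=CC(=O)c1c(O[Si](C(C)C)(C(C)C)C(C)C)cc(O[Si](C(C)C)(C(C)C)C(C)C)c(CC=C(C)C)c1OCc1ccc(O[Si](C(C)C)(C(C)C)C(C)C)c(OC)c1 | intermediate
11 | (2S)-2-[3-methoxy-4-(triisopropylsilyloxy)phenyl]-8-(3-methylbut-2-en-1-yl)-5,7-bis(triisopropylsilyloxy)-2,3-dihydro-4H-chromen-4-one | COc1cc([C@@H]2CC(=O)c3c(O[Si](C(C)C)(C(C)C)C(C)C)cc(O[Si](C(C)C)(C(C)C)C(C)C)c(CC=C(C)C)c3O2)ccc1O[Si](C(C)C)(C(C)C)C(C)C | intermediate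
12 | (2S)-5,7-dihydroxy-2-(4-hydroxy-3-methoxyphenyl)-8-(3-methylbut-2-en-1-yl)-2,3-dihydro-4H-chromen-4-one | COc1cc([C@@H]2CC(=O)c3c(O)cc(O)c(CC=C(C)C)c3O2)ccc1O | target

**Step count and risks**

Total step count: 8. Longest linear sequence: 6 steps (steps 3 to 8, from 4); the two-step branch from vanillin (steps 1 and 2) joins at step 5.

Steps most likely to fail:

1. Step 7. The carbenoid may be diverted into oxonium ylide formation at the ether oxygen with benzyl shift, or the catalyst may discriminate poorly between the two enantiotopic benzylic hydrogens. The fallback sets out from 7 and comes back at 11, forming the C2–aryl bond instead. Compound 7 would be condensed with N,N-dimethylformamide dimethyl acetal (toluene, 90 °C) to the enaminone (E)-3-(dimethylamino)-1-[2-hydroxy-3-(3-methylbut-2-en-1-yl)-4,6-bis(triisopropylsilyloxy)phenyl]prop-2-en-1-one F1. Cyclisation with loss of dimethylamine (2 M HCl, CH2Cl2, rt) should give 8-(3-methylbut-2-en-1-yl)-5,7-bis(triisopropylsilyloxy)-4H-chromen-4-one F2. Separately, commercial 4-bromo-2-methoxyphenol would be silylated (TIPSCl, imidazole, DMF) to (4-bromo-2-methoxyphenoxy)triisopropylsilane F3 and converted (n-BuLi, THF, −78 °C; B(OiPr)3; 1 M HCl work-up) into [3-methoxy-4-(triisopropylsilyloxy)phenyl]boronic acid F4. Enantioselective conjugate addition of F4 to F2 under catalysis by divalent palladium (Pd(OCOCF3)2, tert-butyl pyridine-oxazoline ligand, NH4PF6, H2O, ClCH2CH2Cl, 60 °C), a known asymmetric arylation of chromones to flavanones, should give 11; the ligand enantiomer that delivers (2S) would be used.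

2. Step 4. The bulky silyl chloride may cap the wrong ortho hydroxyl or all three hydroxyls, so that the benzyl ether later ends up on the oxygen remote from the prenyl group. The fallback sets out from 4 (and uses 3) and comes back at 8, fixing the regiochemistry by a sigmatropic sequence. Compound 4 would be monosilylated at its non-chelated para hydroxyl (TIPSCl 1.0 equiv, imidazole, DMF, 0 °C) to 1-[2,6-dihydroxy-4-(triisopropylsilyloxy)phenyl]ethan-1-one F5. One of its two equivalent chelated hydroxyls would be etherified with 3 (PPh3, DIAD, THF) to 1-[2-hydroxy-6-{[3-methoxy-4-(triisopropylsilyloxy)phenyl]methoxy}-4-(triisopropylsilyloxy)phenyl]ethan-1-one F6. The remaining hydroxyl would be etherified with 3-methylbut-2-en-1-ol (PPh3, DIAD, THF) to the prenyl ether 1-[2-{[3-methoxy-4-(triisopropylsilyloxy)phenyl]methoxy}-6-(3-methylbut-2-en-1-yloxy)-4-(triisopropylsilyloxy)phenyl]ethan-1-one F7. A para-Claisen–Cope rearrangement catalysed by trivalent europium (Eu(fod)3, tris(6,6,7,7,8,8,8-heptafluoro-2,2-dimethyloctane-3,5-dionato)europium, CHCl3, 60 °C) should move the prenyl group to the carbon para to its oxygen, which is the carbon between the benzyloxy and silyloxy groups, giving 1-[6-hydroxy-2-{[3-methoxy-4-(triisopropylsilyloxy)phenyl]methoxy}-3-(3-methylbut-2-en-1-yl)-4-(triisopropylsilyloxy)phenyl]ethan-1-one F8. Silylation of the liberated hydroxyl (TIPSCl, imidazole, DMF) should then give 8.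

3. Step 6. The lithium enolate may undergo oxygen-to-oxygen silyl migration from the ortho silyloxy group, or trifluoroacetylation of the hindered enolate may stay incomplete, so that diazo transfer fails. The fallback sets out from 8 and comes back at 10 without generating an enolate. Compound 8 would be heated with N,N-dimethylformamide dimethyl acetal (neat, 100 °C) to the enaminone (E)-3-(dimethylamino)-1-[2-{[3-methoxy-4-(triisopropylsilyloxy)phenyl]methoxy}-3-(3-methylbut-2-en-1-yl)-4,6-bis(triisopropylsilyloxy)phenyl]prop-2-en-1-one F9. Treatment with tosyl azide (MeCN, rt) should give 10 by cycloaddition and fragmentation of the triazoline, a known diazo transfer to enaminones.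

**Further compounds**

F1 | step 7 | (E)-3-(dimethylamino)-1-[2-hydroxy-3-(3-methylbut-2-en-1-yl)-4,6-bis(triisopropylsilyloxy)phenyl]prop-2-en-1-one | CN(C)/C=C/C(=O)c1c(O[Si](C(C)C)(C(C)C)C(C)C)cc(O[Si](C(C)C)(C(C)C)C(C)C)c(CC=C(C)C)c1O
F2 | step 7 | 8-(3-methylbut-2-en-1-yl)-5,7-bis(triisopropylsilyloxy)-4H-chromen-4-one | O=c1ccoc2c(CC=C(C)C)c(O[Si](C(C)C)(C(C)C)C(C)C)cc(O[Si](C(C)C)(C(C)C)C(C)C)c12
F3 | step 7 | (4-bromo-2-methoxyphenoxy)triisopropylsilane | COc1cc(Br)ccc1O[Si](C(C)C)(C(C)C)C(C)C
F4 | step 7 | [3-methoxy-4-(triisopropylsilyloxy)phenyl]boronic acid | COc1cc(B(O)O)ccc1O[Si](C(C)C)(C(C)C)C(C)C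
F5 | step 4 | 1-[2,6-dihydroxy-4-(triisopropylsilyloxy)phenyl]ethan-1-one | CC(=O)c1c(O)cc(O[Si](C(C)C)(C(C)C)C(C)C)cc1O
F6 | step 4 | 1-[2-hydroxy-6-{[3-methoxy-4-(triisopropylsilyloxy)phenyl]methoxy}-4-(triisopropylsilyloxy)phenyl]ethan-1-one | CC(=O)c1c(O)cc(O[Si](C(C)C)(C(C)C)C(C)C)cc1OCc1ccc(O[Si](C(C)C)(C(C)C)C(C)C)c(OC)c1
F7 | step 4 | 1-[2-{[3-methoxy-4-(triisopropylsilyloxy)phenyl]methoxy}-6-(3-methylbut-2-en-1-yloxy)-4-(triisopropylsilyloxy)phenyl]ethan-1-one | CC(=O)c1c(OCC=C(C)C)cc(O[Si](C(C)C)(C(C)C)C(C)C)cc1OCc1ccc(O[Si](C(C)C)(C(C)C)C(C)C)c(OC)c1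
F8 | step 4 | 1-[6-hydroxy-2-{[3-methoxy-4-(triisopropylsilyloxy)phenyl]methoxy}-3-(3-methylbut-2-en-1-yl)-4-(triisopropylsilyloxy)phenyl]ethan-1-one | CC(=O)c1c(O)cc(O[Si](C(C)C)(C(C)C)C(C)C)c(CC=C(C)C)c1OCc1ccc(O[Si](C(C)C)(C(C)C)C(C)C)c(OC)c1
F9 | step 6 | (E)-3-(dimethylamino)-1-[2-{[3-methoxy-4-(triisopropylsilyloxy)phenyl]methoxy}-3-(3-methylbut-2-en-1-yl)-4,6-bis(triisopropylsilyloxy)phenyl]prop-2-en-1-one | CN(C)/C=C/C(=O)c1c(O[Si](C(C)C)(C(C)C)C(C)C)cc(O[Si](C(C)C)(C(C)C)C(C)C)c(CC=C(C)C)c1OCc1ccc(O[Si](C(C)C)(C(C)C)C(C)C)c(OC)c1
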